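**Retrosynthetic overview**
1. Target 13 ⇐ aryl 1,1-dimethylallyl ether 12 by aromatic Claisen rearrangement: the last step frees the chelated 5-OH and places the prenyl group on C6, the only open ortho carbon.
2. 12 ⇐ o-hydroxyaryl tigloyl ketone 10 by asymmetric oxa-Michael closure of the chromanone ring (O1–C2 bond, sets C2 and C3), then methanolysis of the lactone; only the phenol next to the side-chain carbon is free to cyclise.
3. 10 ⇐ phenol 7 by ortho-formylation (8) and rhodium-catalysed hydroacylation of but-2-yne (9), an acid-free way to bring in the acyl group.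
4. 7 ⇐ coumarin 5 by copper hydride asymmetric reduction (sets the side-chain stereocentre); 5 ⇐ 3 + 4 by 7-O-selective palladium allylic etherification; 3 ⇐ 1 + 2 by Pechmann condensation.
5. Ring order: lactone ring first (it also masks the third phenol), chromanone ring second, lactone opened afterwards.

Assumption: the hand of the chiral catalyst in step 3 is written as expected by analogy and would be confirmed on the first run, while that in step 6 is defined as the one that delivers the drawn configuration, which a first run would identify; both antipodes of each catalyst are equally available.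

**Step 1**
Reactants: 1 phloroglucinol; 2 ethyl 3-oxohexanoate
Product: 3 5,7-dihydroxy-4-propyl-2H-chromen-2-one
Conditions: conc. H2SO4, 90 °C, 2 h
Reagents that add atoms: none
Why: Pechmann condensation (transesterification, ring closure onto the arene, dehydration) on a symmetrical triphenol, so there is no regiochemical choice and no stereocentre.

**Step 2**
Reactants: 3 5,7-dihydroxy-4-propyl-2H-chromen-2-one; 4 tert-butyl 2-methylbut-3-en-2-yl carbonate
Product: 5 5-hydroxy-7-[(2-methylbut-3-en-2-yl)oxy]-4-propyl-2H-chromen-2-one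
Conditions: Pd(PPh3)4 (5 mol%), 4 (1.05 equiv), THF, 0 °C
Reagents that add atoms: none
Why: Decarboxylative palladium-catalysed allylic etherification (Tsuji–Trost type), in which the more acidic 7-OH (the 5-OH is shielded by the peri propyl group) attacks the more substituted terminus of the π-prenyl palladium complex to give the kinetic tertiary ether; this marks the one oxygen that must not take part in the later ring closure and that will later deliver the prenyl group.

**Step 3**
Reactants: 5 5-hydroxy-7-[(2-methylbut-3-en-2-yl)oxy]-4-propyl-2H-chromen-2-one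
Product: 7 (4R)-5-hydroxy-7-[(2-methylbut-3-en-2-yl)oxy]-4-propylchroman-2-one, via bis-silylated ketene acetal 6 (not isolated)
Conditions: Cu(OAc)2·H2O (5 mol%), (S)-DTBM-SEGPHOS (5.5 mol%), (EtO)2MeSiH (3 equiv), PhMe, rt; then pH 7 phosphate buffer, THF
Reagents that add atoms: none
Why: Copper hydride asymmetric conjugate reduction of a β,β-disubstituted unsaturated lactone, in which the ligand-controlled hydride delivery to one face of C4 sets the (R) centre; the isolated terminal alkene is not touched and the phenol is silylated in the flask and freed again on hydrolysis.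

**Step 4**
Reactants: 7 (4R)-5-hydroxy-7-[(2-methylbut-3-en-2-yl)oxy]-4-propylchroman-2-one
Product: 8 (4R)-5-hydroxy-7-[(2-methylbut-3-en-2-yl)oxy]-2-oxo-4-propylchromane-6-carbaldehyde
Conditions: MgCl2 (2 equiv), Et3N (3 equiv), (CH2O)n (3 equiv), MeCN, 50 °C
Reagents that add atoms: paraformaldehyde (formaldehyde), C=O
Why: Magnesium-mediated ortho-formylation (Casnati–Skattebøl), in which the magnesium phenoxide of the single free OH directs formaldehyde to C6, its only open ortho carbon, and a second formaldehyde oxidises the benzylic alkoxide by hydride transfer, all under basic conditions that spare the acid-labile tertiary allyl ether and the C4 centre.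

**Step 5**
Reactants: 8 (4R)-5-hydroxy-7-[(2-methylbut-3-en-2-yl)oxy]-2-oxo-4-propylchromane-6-carbaldehyde; 9 but-2-yne
Product: 10 (4R)-5-hydroxy-6-[(2E)-2-methylbut-2-enoyl]-7-[(2-methylbut-3-en-2-yl)oxy]-4-propylchroman-2-one
Conditions: [RhCl(cod)]2 (2.5 mol%), Fe(C5H4PPh2)2 (dppf, 5 mol%), Na2CO3 (10 mol%), 9 (3 equiv), PhMe, sealed tube, 60 °C
Reagents that add atoms: none
Why: Chelation-assisted rhodium-catalysed alkyne hydroacylation of a salicylaldehyde, in which the phenoxide-bound acyl rhodium hydride adds syn across but-2-yne to give the (E)-enone (tigloyl ketone) at a temperature below that of the Claisen rearrangement; no stereocentre is formed.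

**Step 6**
Reactants: 10 (4R)-5-hydroxy-6-[(2E)-2-methylbut-2-enoyl]-7-[(2-methylbut-3-en-2-yl)oxy]-4-propylchroman-2-one
Product: 12 methyl (3R)-3-{(2S,3S)-7-hydroxy-2,3-dimethyl-5-[(2-methylbut-3-en-2-yl)oxy]-4-oxochroman-8-yl}hexanoate, via tricyclic chromanone lactone 11 (not isolated)
Conditions: bifunctional iminophosphorane–thiourea organocatalyst from tert-leucine (10 mol%, as the enantiomer that leads to the 2S series), PhMe, −20 °C; then K2CO3 (0.2 equiv), MeOH, 0 °C
Reagents that add atoms: methanol, CO
Why: Proposed new method: the iminophosphorane deprotonates the only free phenol (the second oxygen is blocked as the tertiary allyl ether, the third is held in the lactone) while the thiourea binds the enone carbonyl, the chiral ion pair closes the ring by 6-endo oxa-Michael addition to one face of the (E)-alkene to form the O1–C2 bond and set C2 as S, and the iminophosphoranium N–H returns the proton to C3 on the same face (syn addition across the E-alkene gives the trans-2,3-dimethyl isomer, 3S, which is also the thermodynamic one and so is reinforced by the brief carbonate stage that opens the aryl lactone to the methyl ester); the closest known reaction types are the cinchona-alkaloid-catalysed intramolecular oxa-Michael addition of o-tigloylphenols, which is cis-selective, and iminophosphorane-catalysed oxa-Michael additions of alcohols to unsaturated esters.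

**Step 7**
Reactants: 12 methyl (3R)-3-{(2S,3S)-7-hydroxy-2,3-dimethyl-5-[(2-methylbut-3-en-2-yl)oxy]-4-oxochroman-8-yl}hexanoate
Product: 13 methyl (3R)-3-[(2S,3S)-5,7-dihydroxy-2,3-dimethyl-6-(3-methylbut-2-en-1-yl)-4-oxochroman-8-yl]hexanoate
Conditions: PhMe, 100 °C, 3 h
Reagents that add atoms: none
Why: Aromatic Claisen rearrangement ([3,3]), in which the 1,1-dimethylallyl group can migrate only to C6 (the other ortho position is the ring-fusion carbon C4a), arrives as the 3-methylbut-2-enyl group by allyl inversion and releases the hydrogen-bonded 5-OH under neutral conditions that leave all three stereocentres untouched.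

**Compound list**
1 | phloroglucinol (benzene-1,3,5-triol) | Oc1cc(O)cc(O)c1 | starting material
2 | ethyl 3-oxohexanoate | CCCC(=O)CC(=O)OCC | starting material
3 | 5,7-dihydroxy-4-propyl-2H-chromen-2-one | CCCC1=CC(=O)Oc2cc(O)cc(O)c21 | intermediate
4 | tert-butyl 2-methylbut-3-en-2-yl carbonate | CC(C)(C)OC(=O)OC(C)(C)C=C | starting material
5 | 5-hydroxy-7-[(2-methylbut-3-en-2-yl)oxy]-4-propyl-2H-chromen-2-one | CCCC1=CC(=O)Oc2cc(OC(C)(C)C=C)cc(O)c21 | intermediate
6 | (4R)-2,5-bis{[diethoxy(methyl)silyl]oxy}-7-[(2-methylbut-3-en-2-yl)oxy]-4-propyl-4H-chromene | CCC[C@@H]1C=C(O[Si](C)(OCC)OCC)Oc2cc(OC(C)(C)C=C)cc(O[Si](C)(OCC)OCC)c21 | intermediate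
7 | (4R)-5-hydroxy-7-[(2-methylbut-3-en-2-yl)oxy]-4-propylchroman-2-one | CCC[C@@H]1CC(=O)Oc2cc(OC(C)(C)C=C)cc(O)c21 | intermediate
8 | (4R)-5-hydroxy-7-[(2-methylbut-3-en-2-yl)oxy]-2-oxo-4-propylchromane-6-carbaldehyde | CCC[C@@H]1CC(=O)Oc2cc(OC(C)(C)C=C)c(C=O)c(O)c21 | intermediate
9 | but-2-yne | CC#CC | starting material
10 | (4R)-5-hydroxy-6-[(2E)-2-methylbut-2-enoyl]-7-[(2-methylbut-3-en-2-yl)oxy]-4-propylchroman-2-one | CCC[C@@H]1CC(=O)Oc2cc(OC(C)(C)C=C)c(C(=O)/C(C)=C/C)c(O)c21 | intermediate
11 | (2S,3S,10R)-2,3-dimethyl-5-[(2-methylbut-3-en-2-yl)oxy]-10-propyl-2,3,9,10-tetrahydro-4H,8H-pyrano[2,3-f]chromene-4,8-dione (chromanone ring fused through O at C5 and C at C6 of the dihydrocoumarin) | CCC[C@@H]1CC(=O)Oc2cc(OC(C)(C)C=C)c3c(c21)O[C@@H](C)[C@H](C)C3=O | intermediate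
12 | methyl (3R)-3-{(2S,3S)-7-hydroxy-2,3-dimethyl-5-[(2-methylbut-3-en-2-yl)oxy]-4-oxochroman-8-yl}hexanoate | CCC[C@H](CC(=O)OC)c1c(O)cc(OC(C)(C)C=C)c2c1O[C@@H](C)[C@H](C)C2=O | intermediate
13 | methyl (3R)-3-[(2S,3S)-5,7-dihydroxy-2,3-dimethyl-6-(3-methylbut-2-en-1-yl)-4-oxochroman-8-yl]hexanoate | CCC[C@H](CC(=O)OC)c1c(O)c(CC=C(C)C)c(O)c2c1O[C@@H](C)[C@H](C)C2=O | target

**Step count and risks**

Total steps: 7. Longest linear sequence: 7 steps (1 → 13).

Steps most likely to fail:

- **Step 3 (copper hydride reduction).** C4 is β,β-disubstituted and hindered by the peri oxygen, the substrate carries a free phenol, and the sense of induction is assumed. The fallback builds the stereocentre by C–C bond formation instead of reduction and sets out from 1. Iminium-catalysed Friedel–Crafts alkylation and hemiacetal closure of excess 1 with (E)-hex-2-enal (diphenylprolinol trimethylsilyl ether, 10 mol%) gives the lactol (4R)-4-propylchromane-2,5,7-triol F1. Oxidation with Ag2CO3 on Celite (PhMe, 80 °C) gives (4R)-5,7-dihydroxy-4-propylchroman-2-one F2. Etherification of F2 with 4 and Pd(PPh3)4 at the unhindered 7-OH comes back to the route at 7.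

- **Step 5 (alkyne hydroacylation).** The aldehyde is flanked on both sides, the neighbouring vinyl group could insert intramolecularly, and the temperature is capped by the Claisen threshold. The fallback replaces C–H activation by carbonyl addition and oxidation and sets out from 8. Nozaki–Hiyama–Kishi addition of (E)-2-bromobut-2-ene (CrCl2, cat. NiCl2, DMF, rt) gives the allylic alcohol (4R)-5-hydroxy-6-[(2E)-1-hydroxy-2-methylbut-2-en-1-yl]-7-[(2-methylbut-3-en-2-yl)oxy]-4-propylchroman-2-one F3 as a mixture of carbinol epimers. Oxidation with MnO2 (CH2Cl2, rt) comes back to the route at 10.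

- **Step 6 (proposed new oxa-Michael closure).** Neither the level of enantiocontrol at C2 nor the syn protonation is established for this catalyst class. The fallback uses known chemistry, separates the two stereocentres into two events, and sets out from 10. The known cinchona-alkaloid-catalysed intramolecular oxa-Michael addition of o-tigloylphenols (quinidine, 10 mol%, PhCl, rt; cis-selective, C2 set by the alkaloid) gives the cis tricycle (2S,3R,10R)-2,3-dimethyl-5-[(2-methylbut-3-en-2-yl)oxy]-10-propyl-2,3,9,10-tetrahydro-4H,8H-pyrano[2,3-f]chromene-4,8-dione F4. Epimerisation at C3 by soft enolisation (MgI2, Et3N, CH2Cl2) to the more stable trans isomer comes back to the route at 11, which is opened with K2CO3 in MeOH to 12 as in step 6.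

**Further compounds**
F1 | step 3 | (4R)-4-propylchromane-2,5,7-triol (lactol, both anomers) | CCC[C@@H]1CC(O)Oc2cc(O)cc(O)c21
F2 | step 3 | (4R)-5,7-dihydroxy-4-propylchroman-2-one | CCC[C@@H]1CC(=O)Oc2cc(O)cc(O)c21
F3 | step 5 | (4R)-5-hydroxy-6-[(2E)-1-hydroxy-2-methylbut-2-en-1-yl]-7-[(2-methylbut-3-en-2-yl)oxy]-4-propylchroman-2-one | CCC[C@@H]1CC(=O)Oc2cc(OC(C)(C)C=C)c(C(O)/C(C)=C/C)c(O)c21
F4 | step 6 | (2S,3R,10R)-2,3-dimethyl-5-[(2-methylbut-3-en-2-yl)oxy]-10-propyl-2,3,9,10-tetrahydro-4H,8H-pyrano[2,3-f]chromene-4,8-dione | CCC[C@@H]1CC(=O)Oc2cc(OC(C)(C)C=C)c3c(c21)O[C@@H](C)[C@@H](C)C3=O
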